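The constants of these runs appear once percent is turned into molarity.

| flask | solid substrate | remark | time |
|---|---|---|---|
| Thursday's | 1.8 M | run made earlier |  |
| Wednesday's | 2.9 M | run made earlier |  |
| flask | 1.3 M |  | 12 h |

| run | time / h | product / % | starting material / % | solid substrate / % |
|---|---|---|---|---|
| Thursday's | 1.00 | 0 | 2.3 | 95.9 |
| Thursday's | 3.00 | 0 | 2.0 | 93.0 |
| Thursday's | 5.00 | 1.2 | 2.1 | 89.5 |
| Thursday's | 8.00 | 2.2 | 2.6 | 83.6 |
| Thursday's | 12.0 | 4.1 | 2.7 | 76.5 |
| Thursday's | 15.0 | 6.6 | 2.3 | 70.9 |
| Wednesday's | 2.50 | 0.2 | 1.7 | 96.1 |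
| Wednesday's | 5.00 | 0.7 | 1.3 | 93.8 |
| Wednesday's | 8.00 | 0.9 | 1.2 | 90.0 |
| Wednesday's | 10.0 | 2.1 | 1.5 | 87.9 |
| Wednesday's | 12.0 | 2.5 | 1.1 | 85.5 |
| Wednesday's | 15.0 | 4.3 | 1.2 | 81.9 |

(scatter of a reading: 0.3 percentage points)

* amount of product at 12 h, in percent of the solid substrate charged
* concentration of starting material in solution at 12 h, in percent of saturation

- solid, in amounts per volume of the solution: solid substrate
- at the start none of the solid substrate is in solution
- starting material means what is dissolved; the solid is not counted in it
- starting material is what solid substrate becomes in solution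

Bench note for the flask. In Thursday's run [starting material] averages 0.0420 M, in Wednesday's 0.0387 M. Their solids fall by 0.0321 M h⁻¹ and 0.0329 M h⁻¹. Dividing the mean pool 0.0403 M by the mean throughput 0.0325 M h⁻¹ gives the lifetime of starting material in solution, 1.24 h.

The flask's 12 h spans 9.68 lifetimes, so its pool is in a steady state. By that time Thursday's run had lost 0.423 M of solid and Wednesday's 0.421 M, so the flask should lose about as much of its 1.3 M. Product at that time reads 0.0738 M and 0.0725 M, which is 5.63% of this charge. Flat readings give no saturation value. No solid is to be added: Wednesday's larger charge fed the solution at about the same pace.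

The forecast, above this reckoning, holds that “the solution stays essentially saturated” and gives 5.9% (5% to 6.7%) and 97% (88% to 100%).

The flask gives 6.03% and 68.8%.

    starting material → intermediate A (k = 1.01 × 10⁻⁴ s⁻¹)
    solid substrate ⇌ starting material, rate k2*(cs2 - [starting material]) while solid is left; crystals form when [starting material] > cs2 (solubility = 0.0580 M, k = 5.10 × 10⁻⁴ s⁻¹)
    starting material → intermediate B (k = 1.30 × 10⁻⁴ s⁻¹)
    intermediate B → intermediate C (k = 0.00475 s⁻¹)
    intermediate C → intermediate D (k = 0.00265 s⁻¹)
    intermediate A ⇌ intermediate B (K = 0.530, k = 3.36 × 10⁻⁴ s⁻¹)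
    intermediate D → product (k = 1.27 × 10⁻⁵ s⁻¹)

In the flask, refilling has the lifetime 0.545 h, shorter than τ. A pool fed and drained at these paces stands at τ/(τ+1/k2), 69.5% of saturation. Read at 50 h, the same flask has charge over throughput 39.9 h, then 8.15 lifetimes of decay; computed, solid substrate stands at 0% and starting material at 0%.

The numbers in the tables are simulated for an exercise; scatter was added.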